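**Plan**

1. Numbering used here: ring C1 (CH–OAc), C2 (=C, bears the side chain), C3 (=CH), C4 (CMe2), C5 (CHBr), C6 (CH2); C1′ is the side-chain CHBr, C2′ the CH2Cl. The retrosynthesis cuts C1′–Br (invertive bromination of a carbinol) and the acetate, then the ring bonds C1–C2 and C5–C6 in one operation, then the C–B bond of an alkenyl boronate (back to an alkyne) and the acetylide–chloroacetyl bond.
2. Enabling feature: C1 is an oxygen-bearing sp3 carbon flanked by the vinylic C2 and the methylene C6, and C5 carries bromine beside the quaternary C4. C1–O is therefore made as C1–B, C6=C1 is a vinyl group on a borate whose other carbon ligand is C2, and C5 is a bromoalkyl radical from a CHBr2 group.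
3. Forward: the open chain C5–C4–C3=C2(B)–C1′–C2′ is built linearly (acetylide acylation, trans-hydroboration). The only ring, the cyclohexene, closes in step 7 by radical addition of C5 to C6 and 1,2-shift of C2 from boron to C1; the boron is then oxidised to the C1 oxygen.
4. Stereochemistry: C1′ comes from asymmetric transfer hydrogenation (S) and is inverted to (R) in the last step. C5 forms without absolute control. C1 is set cis to C5 by Luche reduction of the enone. The fixed C1′ centre makes the two cis ring antipodes diastereomers, which are separated by chromatography after the reduction, so at most half of the material passes step 9.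

Key step: step 7

Assumption: methyl 2,2-dimethylbut-3-ynoate (1) is taken as a catalogue compound; it is the methyl ester of commercial 2,2-dimethylbut-3-ynoic acid.

**Route**

Step 1
Reactants: 1 methyl 2,2-dimethylbut-3-ynoate; 2 2-chloro-N-methoxy-N-methylacetamide
Product: 4 methyl 6-chloro-2,2-dimethyl-5-oxohex-3-ynoate, via lithium acetylide 3 (not isolated)
Conditions: LiN(iPr)2 (1.0 equiv), THF, −78 °C; then 2, −78 to −20 °C; aq. NH4Cl
Reagents that add atoms: none
Why: Acylation of a lithium acetylide with a Weinreb amide (Weinreb ketone synthesis); the ester has no α-hydrogen and a quaternary neighbour, so it survives, and the chelated adduct stops at the ketone.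

Step 2
Reactants: 4 methyl 6-chloro-2,2-dimethyl-5-oxohex-3-ynoate
Product: 5 methyl (5S)-6-chloro-5-hydroxy-2,2-dimethylhex-3-ynoate
Conditions: Ru[(R,R)-TsDPEN](p-cymene) (1 mol %), 2-propanol, rt
Reagents that add atoms: none
Why: Noyori asymmetric transfer hydrogenation of an ynone under base-free conditions; the catalyst tells the alkynyl group from the CH2Cl group, and the (R,R) ligand should give the (5S) chlorohydrin (the facial sense known for alkynyl methyl ketones, with the descriptor changed by the chlorine).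

Step 3
Reactants: 5 methyl (5S)-6-chloro-5-hydroxy-2,2-dimethylhex-3-ynoate
Product: 6 methyl (5S)-5-[(tert-butyldimethylsilyl)oxy]-6-chloro-2,2-dimethylhex-3-ynoate
Conditions: TBSCl, imidazole, DMF, rt
Reagents that add atoms: tert-butyldimethylsilyl chloride, CC(C)(C)[Si](C)(C)Cl
Why: Standard silylation of a secondary alcohol; it shields the carbinol from the hydride, Grignard and oxidising reagents of the later steps.

Step 4
Reactants: 6 methyl (5S)-5-[(tert-butyldimethylsilyl)oxy]-6-chloro-2,2-dimethylhex-3-ynoate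
Product: 7 (5S)-5-[(tert-butyldimethylsilyl)oxy]-6-chloro-2,2-dimethylhex-3-ynal
Conditions: iBu2AlH (1.1 equiv), CH2Cl2, −78 °C; aq. potassium sodium tartrate
Reagents that add atoms: none
Why: Partial reduction of an ester with diisobutylaluminium hydride; the hindered tetrahedral aluminate should persist at −78 °C and give the aldehyde only on work-up.

Step 5
Reactants: 7 (5S)-5-[(tert-butyldimethylsilyl)oxy]-6-chloro-2,2-dimethylhex-3-ynal
Product: 8 tert-butyl{[(2S)-6,6-dibromo-1-chloro-5,5-dimethylhex-3-yn-2-yl]oxy}dimethylsilane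
Conditions: (PhO)3P, Br2, CH2Cl2, −78 °C (reagent preformed); then Et3N, 7, −78 °C to rt
Reagents that add atoms: bromine, BrBr
Why: Deoxygenative gem-dibromination of an aldehyde with the triphenyl phosphite–bromine reagent; the aldehyde cannot enolise, so no vinyl bromide can form, and preforming the reagent at low temperature should spare the silyl ether and the alkyne.

Step 6
Reactants: 8 tert-butyl{[(2S)-6,6-dibromo-1-chloro-5,5-dimethylhex-3-yn-2-yl]oxy}dimethylsilane
Product: 9 2-[(2S,3E)-6,6-dibromo-2-[(tert-butyldimethylsilyl)oxy]-1-chloro-5,5-dimethylhex-3-en-3-yl]-4,4,5,5-tetramethyl-1,3,2-dioxaborolane (boron cis to the quaternary carbon)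
Conditions: HBpin, [Cp*Ru(MeCN)3]PF6 (5 mol %), CH2Cl2, 0 °C to rt
Reagents that add atoms: pinacolborane, [H]B1OC(C)(C)C(C)(C)O1
Why: Ruthenium-catalysed trans-hydroboration of an internal alkyne; anti addition of H and B puts boron cis to the quaternary carbon (the geometry the ring closure needs), and the quaternary centre should steer boron to the distal alkyne carbon.

Step 7
Reactants: 9 2-[(2S,3E)-6,6-dibromo-2-[(tert-butyldimethylsilyl)oxy]-1-chloro-5,5-dimethylhex-3-en-3-yl]-4,4,5,5-tetramethyl-1,3,2-dioxaborolane; 10 vinylmagnesium bromide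
Product: 13 5-bromo-2-[(1S)-1-[(tert-butyldimethylsilyl)oxy]-2-chloroethyl]-4,4-dimethylcyclohex-2-en-1-ol (mixture of C1/C5 stereoisomers), via borate complex 11 (not isolated), via allylic boronate 12 (not isolated)
Conditions: 10 (1.1 equiv), THF, −78 to 0 °C; then DMSO, fac-Ir(ppy)3 (1 mol %), blue LEDs, rt; then 30% H2O2, aq. NaOH, 0 °C
Reagents that add atoms: hydrogen peroxide, OO
Why: Proposed new method: photoreductive cleavage of one C–Br bond of the CHBr2 group gives a secondary α-bromoalkyl radical at C5 that adds to the terminal carbon of the boron-bound vinyl group (the future C6) in a 7-endo-trig closure, and one-electron oxidation of the resulting α-boryl radical anion (by the oxidised photocatalyst or by chain transfer to another CHBr2 group) triggers a 1,2-metallate shift of the alkenyl carbon C2 from boron to C1, which contracts the seven-membered borate ring to the cyclohexene. The closest known reaction type is the three-component radical-polar crossover (conjunctive) coupling of vinyl boronate complexes with alkyl halides; here the radical precursor and the migrating group sit in one molecule, so two components give an annulation. The step needs attack at the vinyl terminus to outrun hydrogen abstraction or reduction of the radical; the cis arrangement of boron and the quaternary carbon on the C2=C3 double bond, the gem-dimethyl group and the stabilisation of the α-boryl radical should secure this, and since the pinacol oxygens do not migrate only C2 can move. C5 is formed in the radical addition without facial control and C1 in the migration under control of the ring conformation only, so 13 is expected as a mixture of ring stereoisomers beside the fixed (1′S) centre. Oxidation of the allylic C–B bond with retention then places the oxygen on C1 without allylic transposition.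

Step 8
Reactants: 13 5-bromo-2-[(1S)-1-[(tert-butyldimethylsilyl)oxy]-2-chloroethyl]-4,4-dimethylcyclohex-2-en-1-ol (mixture of C1/C5 stereoisomers)
Product: 14 5-bromo-2-[(1S)-1-[(tert-butyldimethylsilyl)oxy]-2-chloroethyl]-4,4-dimethylcyclohex-2-en-1-one (both C5 epimers)
Conditions: Dess–Martin periodinane, CH2Cl2, 0 °C to rt
Reagents that add atoms: none
Why: Dess–Martin oxidation of the allylic alcohol under non-basic conditions, chosen so that the β-bromo ketone does not lose HBr; it erases the uncontrolled C1 centre, leaving only the two C5 epimers.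

Step 9
Reactants: 14 5-bromo-2-[(1S)-1-[(tert-butyldimethylsilyl)oxy]-2-chloroethyl]-4,4-dimethylcyclohex-2-en-1-one (both C5 epimers)
Product: 15 (1R,5S)-5-bromo-2-[(1S)-1-[(tert-butyldimethylsilyl)oxy]-2-chloroethyl]-4,4-dimethylcyclohex-2-en-1-ol
Conditions: NaBH4, CeCl3·7H2O, MeOH, −78 °C; chromatography on silica gel
Reagents that add atoms: none
Why: Luche 1,2-reduction; axial hydride delivery to the half-chair with equatorial C5–Br should place the hydroxyl cis to bromine in each C5 epimer (as in the reduction of carvone to cis-carveol), so the (5S) epimer of 14 gives 15, while the (5R) epimer gives the (1S,5R) cis diastereomer, which differs from 15 in the relative configuration of the neighbouring C1 and C1′ centres and is removed by chromatography.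

Step 10
Reactants: 15 (1R,5S)-5-bromo-2-[(1S)-1-[(tert-butyldimethylsilyl)oxy]-2-chloroethyl]-4,4-dimethylcyclohex-2-en-1-ol
Product: 16 (1R,5S)-5-bromo-2-[(1S)-1-[(tert-butyldimethylsilyl)oxy]-2-chloroethyl]-4,4-dimethylcyclohex-2-en-1-yl acetate
Conditions: Ac2O, DMAP (cat.), pyridine, CH2Cl2, 0 °C to rt
Reagents that add atoms: acetic anhydride, CC(=O)OC(C)=O
Why: DMAP-catalysed acetylation of the secondary allylic alcohol; no stereocentre is touched and the silyl ether keeps the side-chain oxygen apart.

Step 11
Reactants: 16 (1R,5S)-5-bromo-2-[(1S)-1-[(tert-butyldimethylsilyl)oxy]-2-chloroethyl]-4,4-dimethylcyclohex-2-en-1-yl acetate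
Product: 17 (1R,5S)-5-bromo-2-[(1S)-2-chloro-1-hydroxyethyl]-4,4-dimethylcyclohex-2-en-1-yl acetate
Conditions: HF·pyridine, THF, 0 °C to rt
Reagents that add atoms: none
Why: Acidic fluoride desilylation; it avoids the basic conditions under which the acetate could migrate to the freed hydroxyl.

Step 12
Reactants: 17 (1R,5S)-5-bromo-2-[(1S)-2-chloro-1-hydroxyethyl]-4,4-dimethylcyclohex-2-en-1-yl acetate
Product: 18 (1R,5S)-5-bromo-2-[(1R)-1-bromo-2-chloroethyl]-4,4-dimethylcyclohex-2-en-1-yl acetate
Conditions: PPh3, CBr4, CH2Cl2, 0 °C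
Reagents that add atoms: carbon tetrabromide, BrC(Br)(Br)Br
Why: Appel bromination with SN2 inversion turns the (1′S) alcohol into the (1′R) bromide; the SN2′ site C3 is shielded by the adjacent quaternary carbon and the β-chlorine disfavours ionisation.

**Compound list**

1 | methyl 2,2-dimethylbut-3-ynoate | COC(=O)C(C)(C)C#C | starting material
2 | 2-chloro-N-methoxy-N-methylacetamide | CON(C)C(=O)CCl | starting material
3 | lithium acetylide of 1 | COC(=O)C(C)(C)C#C[Li] | intermediate
4 | methyl 6-chloro-2,2-dimethyl-5-oxohex-3-ynoate | COC(=O)C(C)(C)C#CC(=O)CCl | intermediate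
5 | methyl (5S)-6-chloro-5-hydroxy-2,2-dimethylhex-3-ynoate | COC(=O)C(C)(C)C#C[C@H](O)CCl | intermediate
6 | methyl (5S)-5-[(tert-butyldimethylsilyl)oxy]-6-chloro-2,2-dimethylhex-3-ynoate | COC(=O)C(C)(C)C#C[C@H](O[Si](C)(C)C(C)(C)C)CCl | intermediate
7 | (5S)-5-[(tert-butyldimethylsilyl)oxy]-6-chloro-2,2-dimethylhex-3-ynal | O=CC(C)(C)C#C[C@H](O[Si](C)(C)C(C)(C)C)CCl | intermediate
8 | tert-butyl{[(2S)-6,6-dibromo-1-chloro-5,5-dimethylhex-3-yn-2-yl]oxy}dimethylsilane | BrC(Br)C(C)(C)C#C[C@H](O[Si](C)(C)C(C)(C)C)CCl | intermediate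
9 | 2-[(2S,3E)-6,6-dibromo-2-[(tert-butyldimethylsilyl)oxy]-1-chloro-5,5-dimethylhex-3-en-3-yl]-4,4,5,5-tetramethyl-1,3,2-dioxaborolane | BrC(Br)C(C)(C)/C=C(/[C@H](O[Si](C)(C)C(C)(C)C)CCl)B1OC(C)(C)C(C)(C)O1 | intermediate
10 | vinylmagnesium bromide | C=C[Mg]Br | starting material
11 | bromomagnesium ethenyl[(2S,3E)-6,6-dibromo-2-[(tert-butyldimethylsilyl)oxy]-1-chloro-5,5-dimethylhex-3-en-3-yl](pinacolato)borate | BrC(Br)C(C)(C)/C=C(/[C@H](O[Si](C)(C)C(C)(C)C)CCl)[B-]1(C=C)OC(C)(C)C(C)(C)O1.[Mg+]Br | intermediate
12 | 2-{5-bromo-2-[(1S)-1-[(tert-butyldimethylsilyl)oxy]-2-chloroethyl]-4,4-dimethylcyclohex-2-en-1-yl}-4,4,5,5-tetramethyl-1,3,2-dioxaborolane (mixture of C1/C5 stereoisomers) | CC1(C)OB(OC1(C)C)C1CC(Br)C(C)(C)C=C1[C@H](O[Si](C)(C)C(C)(C)C)CCl | intermediate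
13 | 5-bromo-2-[(1S)-1-[(tert-butyldimethylsilyl)oxy]-2-chloroethyl]-4,4-dimethylcyclohex-2-en-1-ol (mixture of C1/C5 stereoisomers) | OC1CC(Br)C(C)(C)C=C1[C@H](O[Si](C)(C)C(C)(C)C)CCl | intermediate
14 | 5-bromo-2-[(1S)-1-[(tert-butyldimethylsilyl)oxy]-2-chloroethyl]-4,4-dimethylcyclohex-2-en-1-one (both C5 epimers) | O=C1CC(Br)C(C)(C)C=C1[C@H](O[Si](C)(C)C(C)(C)C)CCl | intermediate
15 | (1R,5S)-5-bromo-2-[(1S)-1-[(tert-butyldimethylsilyl)oxy]-2-chloroethyl]-4,4-dimethylcyclohex-2-en-1-ol | O[C@@H]1C[C@H](Br)C(C)(C)C=C1[C@H](O[Si](C)(C)C(C)(C)C)CCl | intermediate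
16 | (1R,5S)-5-bromo-2-[(1S)-1-[(tert-butyldimethylsilyl)oxy]-2-chloroethyl]-4,4-dimethylcyclohex-2-en-1-yl acetate | CC(=O)O[C@@H]1C[C@H](Br)C(C)(C)C=C1[C@H](O[Si](C)(C)C(C)(C)C)CCl | intermediate
17 | (1R,5S)-5-bromo-2-[(1S)-2-chloro-1-hydroxyethyl]-4,4-dimethylcyclohex-2-en-1-yl acetate | CC(=O)O[C@@H]1C[C@H](Br)C(C)(C)C=C1[C@H](O)CCl | intermediate
18 | (1R,5S)-5-bromo-2-[(1R)-1-bromo-2-chloroethyl]-4,4-dimethylcyclohex-2-en-1-yl acetate | CC(=O)O[C@@H]1C[C@H](Br)C(C)(C)C=C1[C@@H](Br)CCl | target

Total step count: 12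
Longest linear sequence: 12 steps (1 to 18)

**Steps most likely to fail**

Step 7 (proposed new method). The borate may form incompletely at the crowded boron, the Grignard reagent may exchange with the CHBr2 group, or the C5 radical may be reduced or abstract hydrogen before the 7-endo addition. Fallback with known reaction types, setting out from 9: Kharasch atom-transfer radical addition of the CHBr2 group to vinyl acetate (RuCl2(PPh3)3, toluene, 80 °C) should make the C5–C6 bond first and give (5E,7S)-1,3-dibromo-7-[(tert-butyldimethylsilyl)oxy]-8-chloro-4,4-dimethyl-6-(4,4,5,5-tetramethyl-1,3,2-dioxaborolan-2-yl)oct-5-en-1-yl acetate F1. Mild hydrolysis of the α-bromoalkyl acetate (aq. NaHCO3, THF) should give (5E,7S)-3-bromo-7-[(tert-butyldimethylsilyl)oxy]-8-chloro-4,4-dimethyl-6-(4,4,5,5-tetramethyl-1,3,2-dioxaborolan-2-yl)oct-5-enal F2. Rhodium-catalysed intramolecular 1,2-addition of the alkenyl boronate to the aldehyde ([Rh(cod)OH]2, dioxane–water, rt) should then close the C1–C2 bond and come back to the route at 13.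

Step 6. Boron may be delivered to the wrong alkyne carbon, or the catalyst may not turn over at an alkyne flanked by a quaternary carbon and a silyloxy-bearing carbon. Fallback, setting out from 5, with the free hydroxyl directing the metal: trans-hydrostannation ([Cp*RuCl]4, Bu3SnH, CH2Cl2) should give methyl (3Z,5R)-6-chloro-5-hydroxy-2,2-dimethyl-4-(tributylstannyl)hex-3-enoate F3. Iododestannylation (I2, CH2Cl2, 0 °C) gives methyl (3Z,5R)-6-chloro-5-hydroxy-4-iodo-2,2-dimethylhex-3-enoate F4. Silylation (TBSCl, imidazole) gives methyl (3Z,5R)-5-[(tert-butyldimethylsilyl)oxy]-6-chloro-4-iodo-2,2-dimethylhex-3-enoate F5. Reduction with iBu2AlH at −78 °C gives (3Z,5R)-5-[(tert-butyldimethylsilyl)oxy]-6-chloro-4-iodo-2,2-dimethylhex-3-enal F6. Dibromination with (PhO)3P/Br2 gives tert-butyl{[(2R,3Z)-6,6-dibromo-1-chloro-3-iodo-5,5-dimethylhex-3-en-2-yl]oxy}dimethylsilane F7. Miyaura borylation with retention (B2pin2, PdCl2(PPh3)2, PPh3, KOPh, toluene, 50 °C) comes back to the route at 9. The carbinol configuration is unchanged throughout; the descriptor changes only because tin or iodine raises the priority of the alkenyl carbon.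

Step 9. The β-bromo ketone may lose HBr under the borohydride conditions to give the cross-conjugated dienone, hydride delivery may show poor facial selectivity, or the two cis diastereomers may fail to separate. Fallback, setting out from 13 and avoiding the ketone altogether: lipase-catalysed transesterification (immobilised Burkholderia cepacia lipase, vinyl acetate, MTBE, 35 °C) should acylate only those stereoisomers of 13 whose carbinol centre is (R) (large alkenyl side, medium CH2 side). This would give 16 together with its C5 epimer (1R,5R)-5-bromo-2-[(1S)-1-[(tert-butyldimethylsilyl)oxy]-2-chloroethyl]-4,4-dimethylcyclohex-2-en-1-yl acetate F8, while the (1S)-configured alcohols stay unreacted. The alcohols are removed, the cis and trans acetates are separated by chromatography, and the route continues from 16, at the price of a smaller usable share of the material.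

Further compounds
F1 | step 7 | (5E,7S)-1,3-dibromo-7-[(tert-butyldimethylsilyl)oxy]-8-chloro-4,4-dimethyl-6-(4,4,5,5-tetramethyl-1,3,2-dioxaborolan-2-yl)oct-5-en-1-yl acetate (boron cis to C4, C1 and C3 unspecified) | CC(=O)OC(Br)CC(Br)C(C)(C)/C=C(/[C@H](O[Si](C)(C)C(C)(C)C)CCl)B1OC(C)(C)C(C)(C)O1
F2 | step 7 | (5E,7S)-3-bromo-7-[(tert-butyldimethylsilyl)oxy]-8-chloro-4,4-dimethyl-6-(4,4,5,5-tetramethyl-1,3,2-dioxaborolan-2-yl)oct-5-enal (boron cis to C4, C3 unspecified) | O=CCC(Br)C(C)(C)/C=C(/[C@H](O[Si](C)(C)C(C)(C)C)CCl)B1OC(C)(C)C(C)(C)O1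
F3 | step 6 | methyl (3Z,5R)-6-chloro-5-hydroxy-2,2-dimethyl-4-(tributylstannyl)hex-3-enoate | COC(=O)C(C)(C)/C=C(/[C@H](O)CCl)[Sn](CCCC)(CCCC)CCCC
F4 | step 6 | methyl (3Z,5R)-6-chloro-5-hydroxy-4-iodo-2,2-dimethylhex-3-enoate | COC(=O)C(C)(C)/C=C(/[C@H](O)CCl)I
F5 | step 6 | methyl (3Z,5R)-5-[(tert-butyldimethylsilyl)oxy]-6-chloro-4-iodo-2,2-dimethylhex-3-enoate | COC(=O)C(C)(C)/C=C(/[C@H](O[Si](C)(C)C(C)(C)C)CCl)I
F6 | step 6 | (3Z,5R)-5-[(tert-butyldimethylsilyl)oxy]-6-chloro-4-iodo-2,2-dimethylhex-3-enal | O=CC(C)(C)/C=C(/[C@H](O[Si](C)(C)C(C)(C)C)CCl)I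
F7 | step 6 | tert-butyl{[(2R,3Z)-6,6-dibromo-1-chloro-3-iodo-5,5-dimethylhex-3-en-2-yl]oxy}dimethylsilane | BrC(Br)C(C)(C)/C=C(/[C@H](O[Si](C)(C)C(C)(C)C)CCl)I
F8 | step 9 | (1R,5R)-5-bromo-2-[(1S)-1-[(tert-butyldimethylsilyl)oxy]-2-chloroethyl]-4,4-dimethylcyclohex-2-en-1-yl acetate | CC(=O)O[C@@H]1C[C@@H](Br)C(C)(C)C=C1[C@H](O[Si](C)(C)C(C)(C)C)CCl
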